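**Retrosynthetic overview**
- The strategy rests on the C3–C4 bond of the pyrrole ring (N1, C2–C5). C3 and C4 each sit next to a carbon that comes from a ketone carbonyl (C2 carrying CHO, C5 carrying the henicosyl chain), so C3–C4 is the central bond of a 1,4-diketone.
- Pyrrole ⇒ 1,1-dimethoxyhexacosane-2,5-dione (Paal–Knorr), with the formyl group masked as a dimethyl acetal until the ring exists.
- C3–C4 ⇒ oxidative union of two methyl-ketone enol ethers held on one diisopropylsilyl tether, assembled from the kinetic lithium enolates of tricosan-2-one and 1,1-dimethoxypropan-2-one.
- Tricosan-2-one ⇒ docosanoic acid + MeLi. The only ring, the pyrrole, is closed last.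

Key step: step 4

Assumption: the target has no stereocentre, so no stereocontrol is needed; MeLi and LiN(iPr)2 are taken as commercial solutions, and the moisture-sensitive silanes 7 and 10 are handled under argon.

**Step 1**
Reactants: 1 docosanoic acid
Product: 4 tricosan-2-one, via lithium docosanoate 2 (not isolated), via dilithium tricosane-2,2-diolate 3 (not isolated)
Conditions: MeLi (2.2 equiv), THF/Et2O, 0 °C to rt; inverse quench into cold 1 M aq HCl
Reagents that add atoms: methyllithium, [Li]C
Why: Addition of MeLi to the lithium carboxylate (organolithium ketone synthesis from a carboxylic acid) should stop at the dilithium gem-diolate, which collapses to the ketone only in the acidic inverse quench, when no MeLi is left to add again; no stereocentre is formed.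

**Step 2**
Reactants: 4 tricosan-2-one; 5 dichlorodiisopropylsilane
Product: 7 chloro(diisopropyl)(tricos-1-en-2-yloxy)silane, via lithium tricos-1-en-2-olate 6 (not isolated)
Conditions: LiN(iPr)2 (1.1 equiv), THF, −78 °C; cannulate into iPr2SiCl2 (3 equiv), THF, −78 °C to rt; strip volatiles under high vacuum, pentane, filter under argon, use crude
Reagents that add atoms: none
Why: Kinetic enolisation by the hindered lithium amide should remove a proton from the methyl group and not from C3, and O-silylation of the enolate (silyl enol ether formation) under inverse addition into excess dichlorosilane should stop at the monochloride because a second displacement at the hindered silicon is slow; any minor internal enol ether isomer would be removed at diketone 11.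

**Step 3**
Reactants: 7 chloro(diisopropyl)(tricos-1-en-2-yloxy)silane; 8 1,1-dimethoxypropan-2-one
Product: 10 (3,3-dimethoxyprop-1-en-2-yloxy)diisopropyl(tricos-1-en-2-yloxy)silane, via lithium 3,3-dimethoxyprop-1-en-2-olate 9 (not isolated)
Conditions: 8, LiN(iPr)2 (1.2 equiv), THF, −78 °C; then 7 in THF, DMPU, −78 °C to rt; pentane, filtration through Et3N-deactivated silica
Reagents that add atoms: none
Why: Ketone 8 should be deprotonated at its methyl group (the acetal CH is hindered and its anion is destabilised by the two oxygens), and the lithium enolate, loosened by DMPU, should displace chloride from silicon through oxygen (O-silylation), the two isopropyl groups keeping the mixed bis-enol ether from redistributing; no stereocentre is formed.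

**Step 4**
Reactants: 10 (3,3-dimethoxyprop-1-en-2-yloxy)diisopropyl(tricos-1-en-2-yloxy)silane
Product: 11 1,1-dimethoxyhexacosane-2,5-dione
Conditions: (NH4)2Ce(NO3)6 (2.2 equiv), NaHCO3 (4.4 equiv), MeCN/EtCN/CH2Cl2, −10 °C; aq NaHCO3 work-up
Reagents that add atoms: none
Why: Tetravalent cerium should remove one electron from the more electron-rich, alkyl-substituted enol ether to give a radical cation whose CH2 terminus adds to the CH2 terminus of the tethered partner; the resulting α-silyloxy radical is oxidised by a second equivalent, and loss of the diisopropylsilyl unit releases both carbonyls, so the future C3–C4 bond is the only skeletal bond made. The closest known reaction type is the (NH4)2Ce(NO3)6-mediated oxidative coupling of unsymmetrical dialkylsilyl bis-enol ethers of ketones to 1,4-diketones, here applied to two methyl-ketone-derived enol ethers. No ring is kept: the carbon–carbon bond forms through a transient seven-membered 1,3-dioxa-2-silacycle (7-endo-trig attack) that opens when silicon leaves. No stereocentre arises, because both coupling carbons are CH2 groups. The step needs cross-coupling over homodimerisation, which the O–Si–O tether secures by making the union intramolecular, and coupling at the methyl-derived carbons, which the terminal enol ether regiochemistry fixed in steps 2 and 3 secures. It also needs the dimethyl acetal to survive the Lewis-acidic oxidant, which the NaHCO3 buffer and the low temperature should ensure.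

**Step 5**
Reactants: 11 1,1-dimethoxyhexacosane-2,5-dione
Product: 13 5-henicosyl-1H-pyrrole-2-carbaldehyde, via 2-(dimethoxymethyl)-5-henicosyl-1H-pyrrole 12 (not isolated)
Conditions: NH4OAc (10 equiv), MeOH/THF, 50 °C; then AcOH/H2O/THF, rt
Reagents that add atoms: ammonium acetate, CC(=O)[O-].[NH4+]; water, O
Why: In a Paal–Knorr pyrrole synthesis ammonia should condense with the C2 and C5 carbonyls and aromatise by double dehydration; the acetal is slow to ionise while it sits next to a ketone but ionises readily through an azafulvenium ion once it sits on the electron-rich pyrrole, so buffered aqueous acetic acid should then release the formyl group without isolation of the labile acetal; no stereocentre is formed.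

**Compound list**
1 | docosanoic acid | CCCCCCCCCCCCCCCCCCCCCC(=O)O | starting material
2 | lithium docosanoate | CCCCCCCCCCCCCCCCCCCCCC(=O)[O-].[Li+] | intermediate
3 | dilithium tricosane-2,2-diolate | CCCCCCCCCCCCCCCCCCCCCC(C)([O-])[O-].[Li+].[Li+] | intermediate
4 | tricosan-2-one | CCCCCCCCCCCCCCCCCCCCCC(C)=O | intermediate
5 | dichlorodiisopropylsilane | CC(C)[Si](Cl)(Cl)C(C)C | starting material
6 | lithium tricos-1-en-2-olate | C=C([O-])CCCCCCCCCCCCCCCCCCCCC.[Li+] | intermediate
7 | chloro(diisopropyl)(tricos-1-en-2-yloxy)silane | C=C(CCCCCCCCCCCCCCCCCCCCC)O[Si](Cl)(C(C)C)C(C)C | intermediate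
8 | 1,1-dimethoxypropan-2-one | CC(=O)C(OC)OC | starting material
9 | lithium 3,3-dimethoxyprop-1-en-2-olate | C=C([O-])C(OC)OC.[Li+] | intermediate
10 | (3,3-dimethoxyprop-1-en-2-yloxy)diisopropyl(tricos-1-en-2-yloxy)silane (mixed diisopropylsilyl bis-enol ether) | C=C(CCCCCCCCCCCCCCCCCCCCC)O[Si](C(C)C)(C(C)C)OC(=C)C(OC)OC | intermediate
11 | 1,1-dimethoxyhexacosane-2,5-dione | COC(OC)C(=O)CCC(=O)CCCCCCCCCCCCCCCCCCCCC | intermediate
12 | 2-(dimethoxymethyl)-5-henicosyl-1H-pyrrole | COC(OC)c1ccc(CCCCCCCCCCCCCCCCCCCCC)[nH]1 | intermediate
13 | 5-henicosyl-1H-pyrrole-2-carbaldehyde | CCCCCCCCCCCCCCCCCCCCCc1ccc(C=O)[nH]1 | target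

**Total step count:** 5
**Longest linear sequence:** 5 steps (1 → 4 → 7 → 10 → 11 → 13)

**Steps most likely to fail**

1. Step 4. The radical cation may lose silicon and fall back to the two parent ketones, or be trapped by nitrate, faster than it adds to the inductively deactivated, acetal-bearing enol ether; the acetal may also be partly cleaved by the acidic oxidant. The fallback is a Stetter reaction, which sets out from 1 and 8 and comes back at 11. Acid 1 would be reduced with LiAlH4 (THF, reflux) to docosan-1-ol F1 and oxidised (SO3·pyridine, DMSO, Et3N, CH2Cl2, rt) to docosanal F2. Enolate 9, made from 8 as in step 3, would be aminomethylated with dimethyl(methylidene)ammonium iodide to the Mannich base 4-(dimethylamino)-1,1-dimethoxybutan-2-one F3. Heating F2 and F3 with 3-benzyl-5-(2-hydroxyethyl)-4-methylthiazolium chloride and Et3N in EtOH should release 1,1-dimethoxybut-3-en-2-one F4 in the flask by loss of dimethylamine. The carbene-derived acyl anion equivalent of F2 then adds to F4 in conjugate fashion to give 11.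

2. Step 3. O-Silylation of enolate 9 at the hindered silicon of 7 may be slow, allowing proton transfer and self-condensation of 9, scrambling to the symmetrical bis-enol ethers, or hydrolytic loss of 10 on isolation. The fallback drops the tether; it sets out from 4 and 8 and comes back at 11. Enolate 6 (from 4) and enolate 9 (from 8) would each be quenched with Me3SiCl to give trimethyl(tricos-1-en-2-yloxy)silane F5 and (3,3-dimethoxyprop-1-en-2-yloxy)trimethylsilane F6. F5, the more easily oxidised partner, would then be added as the limiting component to (NH4)2Ce(NO3)6/NaHCO3 in MeCN/CH2Cl2 at −10 °C in the presence of a several-fold excess of the cheap F6. This is the known intermolecular oxidative cross-coupling of silyl enol ethers by tetravalent cerium, in which selectivity rests on oxidation potential and stoichiometry. The polar homodimer of F6 should be separable from lipophilic 11.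

3. Step 1. Lithium docosanoate may separate as a gel so that the second addition of MeLi stalls, and ketone released during the quench may take up MeLi again to give the tertiary alcohol. The fallback sets out from 1 and comes back at 4. Acid 1 would be converted with (COCl)2 and catalytic DMF (CH2Cl2, rt) into docosanoyl chloride F7, then with MeNH(OMe)·HCl and Et3N into N-methoxy-N-methyldocosanamide F8. Addition of MeMgBr (THF, 0 °C) should stop at the chelated tetrahedral intermediate, which gives 4 on aqueous acid work-up (Weinreb ketone synthesis).

**Further compounds**
F1 | step 4 | docosan-1-ol | CCCCCCCCCCCCCCCCCCCCCCO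
F2 | step 4 | docosanal | CCCCCCCCCCCCCCCCCCCCCC=O
F3 | step 4 | 4-(dimethylamino)-1,1-dimethoxybutan-2-one | CN(C)CCC(=O)C(OC)OC
F4 | step 4 | 1,1-dimethoxybut-3-en-2-one | C=CC(=O)C(OC)OC
F5 | step 3 | trimethyl(tricos-1-en-2-yloxy)silane | C=C(CCCCCCCCCCCCCCCCCCCCC)O[Si](C)(C)C
F6 | step 3 | (3,3-dimethoxyprop-1-en-2-yloxy)trimethylsilane | C=C(O[Si](C)(C)C)C(OC)OC
F7 | step 1 | docosanoyl chloride | CCCCCCCCCCCCCCCCCCCCCC(=O)Cl
F8 | step 1 | N-methoxy-N-methyldocosanamide | CCCCCCCCCCCCCCCCCCCCCC(=O)N(C)OC
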